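If we want to know how much of a charge of X a gas can bind in a minute, we first set down the scheme and the flask.

    Z ⇌ E, rate k1*(csat - [E]) (k1 = 0.33 s⁻¹, csat = 0.79 mM)
    X + E ⇌ X.E (K2 = 1100 M⁻¹, k2 = 27 M⁻¹ s⁻¹)
    X → D (k3 = 0.0011 s⁻¹)
    E ⇌ J (K4 = 45, k4 = 0.0099 s⁻¹)
    E → Q (k5 = 0.013 s⁻¹)

X 20 mM; Z 0.79 mM (held); time 1.0 min

- at the start none of E is dissolved
- run time (flask): 1.0 min

- how much X.E there is at 1.0 min, in percent of the X charged
- concentration of E in solution at 15 s, in percent of saturation
- the change that raises the amount of X.E at 1.0 min, in percent of the X charged most ("none" if none brings more than 2 percentage points) (elm / alder / none)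
- amount of X.E at 1.0 min, in percent of the X charged, after elm

- elm: doubling the saturation concentration of Z, all else as stated
- alder: doubling the transfer coefficient of step 1, all else as stated

Two numbers seem to quarrel: the equilibrium constant K of capture times the starting X is 22, which reads as tight binding, yet K times the saturation of E is 0.869. Both hold: the first speaks for E and the second for X, whose bound share goes with K[E]. By the forward rate of capture at the charged X, E has a half-life of 1.3 s, short against the run, so we hold E at the balance of its gains and losses. X goes to D with a half-life of 11 min, longer than the run, so we drop D and count E going to J and Q without return.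

g = transfer coefficient + both first-order losses of E = 0.353 s⁻¹

E* = transfer coefficient × saturation / g = 0.739 mM

R = K·E* = 0.813

b = R/(R + one) = 44.8 %, the binding ceiling, the share of X bound once X.E stands at equilibrium with E at E*

We work with the fraction left to go, u = one − y/b, where y is the share bound. It falls as a pseudo-first-order decay, exp(−λt), where k is the capture rate constant and [X] is taken halfway to the ceiling, 15.5 mM:

λ = g·(k/K)·(R + one)/(g + k[X]) = 0.0203 s⁻¹

y = b(one − u) = 31.6 %

At 15 s the same decay gives 11.8 % bound, and the balance of E then stands at 48.6 % of saturation.

Doubling saturation doubles R, so the ceiling rises to 61.9 % and y to 52.5 %. Doubling transfer gives 0.683 s⁻¹, 0.840 and a ceiling of 45.6 %, so y reaches 37.2 %. We choose elm.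

The forecast also chooses elm, on the ground that “Doubling the saturation concentration doubles the gas supply”, and its 29.7 %, 47.5 % and 50 % each stand a little below our figures.

The flask gives 29.6 % and 46.1 %; the better change is elm, which adds 21 percentage points and reaches 50.4 %, against 6.1 points for alder. At 1.00 min the flask already holds 5.29 % as D, and its X.E stands at 66.1 % of the ceiling. The ceiling as reckoned contains no charge of X, so we carry it unchanged to the neighbour flask with 5.0 mM of X, where the halfway [X] is 3.88 mM and the decay gives 39.1 %. That flask reads 37.3 %, with 4.87 % as D.

Its constants are made up, and the outcome is calculated.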